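**Plan**
- Numbering: decalin C4 (gem-dimethyl), C5=C6, C8 (CH-CH3), C9 (quaternary), C10 (ring-fusion CH), C11 (benzylic CH2); arene C1' (on C11), C2' (O-sulfate), C3' (CHO), C4' and C5' (OH), C6' (H).
- Retrosynthesis: the O2'–S bond, the two O-protecting groups and the C3'–CHO bond go first. The arene is then opened at C5'–C6', C1'–C2' and C2'–C3' into a C9-propargyl decalin, an alkoxy(alkenyl)carbene chromium complex and one CO. The alkyne goes back to a C9 aldehyde, and ring B is cut at C7–C8 and C9–C10.
- Enabling feature: O2' and O5' are para, C1' lies between C2' and the unsubstituted C6', and C3' is free before formylation. This is the pattern that a terminal alkyne, a carbene carbon with its vinyl group and a CO ligand give in one ring closure.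
- Forward order: ring A is bought, ring B closes by Diels–Alder reaction, the aldehyde is extended by two carbons to the alkyne, and the arene ring closes by benzannulation. Formylation, sulfation and deprotection follow.
- Stereochemistry: C8/C9 from the Z geometry of the dienophile, C9/C10 from the exo transition state, absolute sense from a chiral oxazaborolidinium catalyst. No stereocentre is formed or touched afterwards.

Key step: step 10

Remark 1: aryl hydrogen sulfates are stable only as salts, so 23 is handled as its ammonium salt and written in the neutral form of the given structure.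
Remark 2: the oxazaborolidinium ion from (R)-α,α-diphenylprolinol is assumed to cover the Re face at C2 of the s-trans bound enal, leaving the Si face that the target needs to the diene. This follows the binding model for 2-substituted enals, and the antipodal catalyst would be used if the sense proved opposite.

**Route**

Step 1
Reactants: 1 2,2-dimethylcyclohexanone
Product: 2 6,6-dimethylcyclohex-1-en-1-yl triflate
Conditions: LiN(i-Pr)2, THF, −78 °C; PhNTf2, −78 → 0 °C
Reagents that add atoms: N-phenylbis(trifluoromethanesulfonimide), O=S(=O)(N(c1ccccc1)S(=O)(=O)C(F)(F)F)C(F)(F)F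
Why: Enol triflate formation from the lithium enolate should give a single regioisomer, because only one α-carbon carries hydrogen.

Step 2
Reactants: 2 6,6-dimethylcyclohex-1-en-1-yl triflate
Product: 3 1-ethenyl-6,6-dimethylcyclohexene
Conditions: CH2=CHSnBu3, Pd(PPh3)4 (3 mol %), LiCl, THF, 65 °C
Reagents that add atoms: tributyl(vinyl)stannane, C=C[Sn](CCCC)(CCCC)CCCC
Why: Stille coupling of an enol triflate with a vinylstannane (oxidative addition to zerovalent palladium, chloride-assisted transmetallation, reductive elimination) should give the 1,3-diene with the ring double bond fixed in position.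

Step 3
Reactants: 4 angelic acid
Product: 5 (Z)-2-methylbut-2-en-1-ol
Conditions: LiAlH4, Et2O, 0 °C → rt; H2O work-up
Reagents that add atoms: none
Why: Hydride reduction of the carboxylic acid runs through carboxylate and aluminium alkoxide stages that offer no path for rotation of the trisubstituted Z alkene.

Step 4
Reactants: 5 (Z)-2-methylbut-2-en-1-ol
Product: 6 angelic aldehyde, (Z)-2-methylbut-2-enal
Conditions: TEMPO (10 mol %), PhI(OAc)2, CH2Cl2, 0 °C → rt; used as a distilled solution
Reagents that add atoms: none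
Why: Oxoammonium (TEMPO) oxidation with PhI(OAc)2 as terminal oxidant is a near-neutral alcohol oxidation that converts Z allylic alcohols into Z enals without geometric isomerisation or over-oxidation.

Step 5
Reactants: 3 1-ethenyl-6,6-dimethylcyclohexene; 6 angelic aldehyde
Product: 7 (1R,2R,8aR)-1,2,5,5-tetramethyl-1,2,3,5,6,7,8,8a-octahydronaphthalene-1-carbaldehyde (decalin C9 aldehyde)
Conditions: oxazaborolidine from (R)-α,α-diphenylprolinol and tri-o-tolylboroxine, activated with HNTf2 (20 mol %), CH2Cl2, −78 → −40 °C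
Reagents that add atoms: none
Why: Enantioselective Diels–Alder reaction under oxazaborolidinium catalysis, in which the formyl-bearing carbon bonds to the ring terminus of the diene (ortho rule), the exo transition state usual for 2-methyl enals places CHO on the face of H-10, the Z geometry is transferred suprafacially so that the C8 methyl is cis to CHO and trans to the C9 methyl, and the catalyst leaves only the Si face of C2 open, which sets C8, C9 and C10 in the absolute sense shown while the non-nucleophilic counter-ion and low temperature disfavour Z to E isomerisation.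

Step 6
Reactants: 7 decalin C9 aldehyde
Product: 9 2-[(1R,2R,8aS)-1,2,5,5-tetramethyl-1,2,3,5,6,7,8,8a-octahydronaphthalen-1-yl]acetaldehyde, via methyl enol ether 8 (not isolated)
Conditions: Ph3P(CH2OMe)Cl, KN(SiMe3)2, THF, 0 °C → rt; then 2 M HCl, THF, rt
Reagents that add atoms: (methoxymethyl)triphenylphosphonium chloride, COC[P+](c1ccccc1)(c1ccccc1)c1ccccc1.[Cl-]; water, O
Why: Wittig methoxymethylenation followed by acid hydrolysis of the enol ether is the standard one-carbon homologation of hindered, non-enolisable aldehydes, and no stereocentre is at risk because C9 is quaternary.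

Step 7
Reactants: 9 homologated aldehyde
Product: 10 (1R,2R,8aS)-1,2,5,5-tetramethyl-1-(prop-2-yn-1-yl)-1,2,3,5,6,7,8,8a-octahydronaphthalene (C9-propargyl decalin)
Conditions: MeC(O)C(N2)P(O)(OMe)2, K2CO3, MeOH, 0 °C → rt
Reagents that add atoms: dimethyl (1-diazo-2-oxopropyl)phosphonate, CC(=O)C(=[N+]=[N-])P(=O)(OC)OC
Why: Seyferth–Gilbert homologation in the Ohira–Bestmann variant converts the aldehyde into the terminal alkyne through a diazoalkene and 1,2-hydrogen shift of the alkylidene carbene under mildly basic conditions.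

Step 8
Reactants: 11 methyl vinyl ether; 12 chromium hexacarbonyl
Product: 15 tetramethylammonium pentacarbonyl(2-methoxyprop-2-enoyl)chromate, via 1-methoxyvinyllithium 13 (not isolated), via lithium acyl chromate 14 (not isolated)
Conditions: t-BuLi, THF, −78 → 0 °C; Cr(CO)6, Et2O, 0 °C → rt; then Me4NBr, H2O
Reagents that add atoms: tetramethylammonium bromide, C[N+](C)(C)C.[Br-]
Why: First half of a Fischer carbene synthesis, in which the α-lithiated vinyl ether adds to a carbonyl ligand of Cr(CO)6 and the acyl chromate is isolated as its storable tetramethylammonium salt.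

Step 9
Reactants: 15 tetramethylammonium acyl chromate
Product: 17 pentacarbonyl[benzyloxy(1-methoxyethenyl)carbene]chromium, via acetoxycarbene complex 16 (not isolated)
Conditions: AcBr, CH2Cl2, −40 °C; then BnOH, −40 → 0 °C
Reagents that add atoms: benzyl alcohol, OCc1ccccc1
Why: O-acylation gives an acyloxycarbene whose acetate is displaced by benzyl alcohol at the carbene carbon (addition–elimination), the established alkoxy exchange for alkoxy groups that cannot be introduced by direct alkylation.

Step 10
Reactants: 10 C9-propargyl decalin; 17 pentacarbonyl[benzyloxy(1-methoxyethenyl)carbene]chromium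
Product: 19 4-(benzyloxy)-5-methoxy-2-{[(1R,2R,8aS)-1,2,5,5-tetramethyl-1,2,3,5,6,7,8,8a-octahydronaphthalen-1-yl]methyl}phenol, via arene Cr(CO)3 complex 18 (not isolated)
Conditions: 17 (1.5 equiv), degassed THF, 50 °C; then air, SiO2, rt
Reagents that add atoms: none
Why: Thermal loss of one CO from 17 lets the alkyne insert into the Cr=C bond with its CH2 terminus next to chromium, so the carbene carbon (C5') bonds to the terminal alkyne carbon (C6'), and CO then inserts at the internal alkyne carbon (C1'–C2') to give a chromium-bound dienylketene. The ring closes by 6π-electrocyclisation of that ketene onto the vinyl CH2 (C2'–C3'), and tautomerisation gives the phenol as its Cr(CO)3 complex 18, from which air removes the metal. The closest known reactions are Dötz benzannulations of isopropenyl- and dihydropyranyl(alkoxy)carbene chromium complexes with terminal alkyl alkynes. No stereocentre is formed, and those of the decalin are insulated from the reacting alkyne by C11. The step needs regioselective insertion, which the steric difference between H and the neopentyl-type CH2 on the alkyne secures, and it needs phenol formation to win over CO-free five-ring formation, which the alkenyl carbene and the coordinating solvent THF secure. The isolated trisubstituted C5=C6 alkene is not a partner for the carbene complex under these conditions.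

Step 11
Reactants: 19 phenol (2'-OH, 4'-OMe, 5'-OBn)
Product: 20 3-(benzyloxy)-6-hydroxy-2-methoxy-5-{[(1R,2R,8aS)-1,2,5,5-tetramethyl-1,2,3,5,6,7,8,8a-octahydronaphthalen-1-yl]methyl}benzaldehyde
Conditions: MgCl2, Et3N, (CH2O)n, MeCN, 80 °C; dilute HCl work-up
Reagents that add atoms: paraformaldehyde (as formaldehyde), C=O
Why: Magnesium-mediated ortho-formylation (Casnati–Skattebøl) directs formaldehyde through the magnesium phenoxide to C3', the only free position ortho to O2', and a second formaldehyde oxidises the benzylic alkoxide to the aldehyde by hydride transfer.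

Step 12
Reactants: 20 salicylaldehyde
Product: 21 4-(benzyloxy)-2-formyl-3-methoxy-6-{[(1R,2R,8aS)-1,2,5,5-tetramethyl-1,2,3,5,6,7,8,8a-octahydronaphthalen-1-yl]methyl}phenyl 2,2,2-trichloroethyl sulfate
Conditions: Cl3CCH2OSO2Cl, Et3N, DMAP, THF, 0 °C → rt
Reagents that add atoms: 2,2,2-trichloroethyl chlorosulfate, ClS(=O)(=O)OCC(Cl)(Cl)Cl
Why: Sulfation of the only free phenol with a chlorosulfate ester (substitution at sulfur, DMAP catalysis) installs the sulfate as a neutral trichloroethyl diester that can be chromatographed and tolerates Lewis acids.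

Step 13
Reactants: 21 protected sulfate diester
Product: 22 2-formyl-3,4-dihydroxy-6-{[(1R,2R,8aS)-1,2,5,5-tetramethyl-1,2,3,5,6,7,8,8a-octahydronaphthalen-1-yl]methyl}phenyl 2,2,2-trichloroethyl sulfate
Conditions: BCl3, C6HMe5, CH2Cl2, −78 → 0 °C; then H2O
Reagents that add atoms: none
Why: BCl3 ether cleavage removes the benzyl group at low temperature with pentamethylbenzene as cation trap and removes the C4' methyl group through the six-membered boron chelate with the ortho formyl group, while the sulfate diester and the trisubstituted alkene should survive at this temperature.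

Step 14
Reactants: 22 catechol sulfate diester
Product: 23 2-formyl-3,4-dihydroxy-6-{[(1R,2R,8aS)-1,2,5,5-tetramethyl-1,2,3,5,6,7,8,8a-octahydronaphthalen-1-yl]methyl}phenyl hydrogen sulfate (target; isolated as ammonium salt)
Conditions: Zn dust, HCO2NH4, MeOH, rt
Reagents that add atoms: none
Why: Reductive β-elimination of the 2,2,2-trichloroethyl group by zinc releases the sulfate monoester under near-neutral conditions that should leave the acid-labile aryl sulfate, the aldehyde and the alkene intact.

**Compound list**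
1 | 2,2-dimethylcyclohexan-1-one | CC1(C)CCCCC1=O | starting material
2 | 6,6-dimethylcyclohex-1-en-1-yl trifluoromethanesulfonate | CC1(C)CCCC=C1OS(=O)(=O)C(F)(F)F | intermediate
3 | 1-ethenyl-6,6-dimethylcyclohex-1-ene | C=CC1=CCCCC1(C)C | intermediate
4 | angelic acid, (Z)-2-methylbut-2-enoic acid | C/C=C(/C)C(=O)O | starting material
5 | (Z)-2-methylbut-2-en-1-ol | C/C=C(/C)CO | intermediate
6 | angelic aldehyde, (Z)-2-methylbut-2-enal | C/C=C(/C)C=O | intermediate
7 | (1R,2R,8aR)-1,2,5,5-tetramethyl-1,2,3,5,6,7,8,8a-octahydronaphthalene-1-carbaldehyde (CHO, H-10 and the C8 methyl on one face, the C9 methyl on the other) | C[C@@H]1CC=C2[C@@H](CCCC2(C)C)[C@]1(C)C=O | intermediate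
8 | (1R,2R,8aS)-1-(2-methoxyethenyl)-1,2,5,5-tetramethyl-1,2,3,5,6,7,8,8a-octahydronaphthalene, E/Z mixture | C[C@@H]1CC=C2[C@@H](CCCC2(C)C)[C@]1(C)C=COC | intermediate
9 | 2-[(1R,2R,8aS)-1,2,5,5-tetramethyl-1,2,3,5,6,7,8,8a-octahydronaphthalen-1-yl]acetaldehyde | C[C@@H]1CC=C2[C@@H](CCCC2(C)C)[C@]1(C)CC=O | intermediate
10 | (1R,2R,8aS)-1,2,5,5-tetramethyl-1-(prop-2-yn-1-yl)-1,2,3,5,6,7,8,8a-octahydronaphthalene | C[C@@H]1CC=C2[C@@H](CCCC2(C)C)[C@]1(C)CC#C | intermediate
11 | methyl vinyl ether | COC=C | starting material
12 | chromium hexacarbonyl, Cr(CO)6 | O=C=[Cr](=C=O)(=C=O)(=C=O)(=C=O)=C=O | starting material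
13 | (1-methoxyethenyl)lithium | [Li]C(=C)OC | intermediate
14 | lithium pentacarbonyl(2-methoxyprop-2-enoyl)chromate | [Li+].[O-]C(C(=C)OC)=[Cr](=C=O)(=C=O)(=C=O)(=C=O)=C=O | intermediate
15 | tetramethylammonium pentacarbonyl(2-methoxyprop-2-enoyl)chromate | C[N+](C)(C)C.[O-]C(C(=C)OC)=[Cr](=C=O)(=C=O)(=C=O)(=C=O)=C=O | intermediate
16 | pentacarbonyl[acetoxy(1-methoxyethenyl)carbene]chromium | CC(=O)OC(C(=C)OC)=[Cr](=C=O)(=C=O)(=C=O)(=C=O)=C=O | intermediate
17 | pentacarbonyl[benzyloxy(1-methoxyethenyl)carbene]chromium | C=C(OC)C(OCc1ccccc1)=[Cr](=C=O)(=C=O)(=C=O)(=C=O)=C=O | intermediate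
18 | tricarbonylchromium complex of 19, Cr(CO)3 bound η6 to the new benzene ring | C[C@@H]1CC=C2[C@@H](CCCC2(C)C)[C@]1(C)Cc1cc(OCc2ccccc2)c(OC)cc1O.O=C=[Cr](=C=O)=C=O | intermediate
19 | 4-(benzyloxy)-5-methoxy-2-{[(1R,2R,8aS)-1,2,5,5-tetramethyl-1,2,3,5,6,7,8,8a-octahydronaphthalen-1-yl]methyl}phenol | C[C@@H]1CC=C2[C@@H](CCCC2(C)C)[C@]1(C)Cc1cc(OCc2ccccc2)c(OC)cc1O | intermediate
20 | 3-(benzyloxy)-6-hydroxy-2-methoxy-5-{[(1R,2R,8aS)-1,2,5,5-tetramethyl-1,2,3,5,6,7,8,8a-octahydronaphthalen-1-yl]methyl}benzaldehyde | C[C@@H]1CC=C2[C@@H](CCCC2(C)C)[C@]1(C)Cc1cc(OCc2ccccc2)c(OC)c(C=O)c1O | intermediate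
21 | 4-(benzyloxy)-2-formyl-3-methoxy-6-{[(1R,2R,8aS)-1,2,5,5-tetramethyl-1,2,3,5,6,7,8,8a-octahydronaphthalen-1-yl]methyl}phenyl 2,2,2-trichloroethyl sulfate | C[C@@H]1CC=C2[C@@H](CCCC2(C)C)[C@]1(C)Cc1cc(OCc2ccccc2)c(OC)c(C=O)c1OS(=O)(=O)OCC(Cl)(Cl)Cl | intermediate
22 | 2-formyl-3,4-dihydroxy-6-{[(1R,2R,8aS)-1,2,5,5-tetramethyl-1,2,3,5,6,7,8,8a-octahydronaphthalen-1-yl]methyl}phenyl 2,2,2-trichloroethyl sulfate | C[C@@H]1CC=C2[C@@H](CCCC2(C)C)[C@]1(C)Cc1cc(O)c(O)c(C=O)c1OS(=O)(=O)OCC(Cl)(Cl)Cl | intermediate
23 | 2-formyl-3,4-dihydroxy-6-{[(1R,2R,8aS)-1,2,5,5-tetramethyl-1,2,3,5,6,7,8,8a-octahydronaphthalen-1-yl]methyl}phenyl hydrogen sulfate | C[C@@H]1CC=C2[C@@H](CCCC2(C)C)[C@]1(C)Cc1cc(O)c(O)c(C=O)c1OS(=O)(=O)O | target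

**Count and risks**
Total: 14 steps. Longest linear sequence: 10 steps (1, 2, 5, 6, 7, 10, 11, 12, 13, 14).

1. Step 5. The Z enal may isomerise to the E enal on the cationic boron Lewis acid before it cycloadds, which would deliver the C8 epimer. Exo and facial selectivity may also be incomplete, and the facial sense rests on a model.

2. Step 10. The unhindered alkoxyvinyl carbene complex may oligomerise or decompose faster than the alkyne inserts, part of the material may cyclise without CO to five-membered products, and the electron-rich phenol may be oxidised during removal of chromium. The fallback sets out from 7 and comes back at 19, giving up the benzannulation in favour of a ready-made arene. Commercial 4-(benzyloxy)-3-methoxyphenol is brominated para to the methoxy group (NBS, MeCN, 0 °C) to 4-(benzyloxy)-2-bromo-5-methoxyphenol F1, which is protected (MOMCl, i-Pr2NEt) as 1-(benzyloxy)-5-bromo-2-methoxy-4-(methoxymethoxy)benzene F2. Bromine–lithium exchange (n-BuLi, THF, −78 °C) and addition to aldehyde 7 give the benzylic carbinol F3. Barton–McCombie deoxygenation follows through the S-methyl xanthate F4 (NaH, CS2, MeI; then Bu3SnH, AIBN, toluene, 90 °C) and gives the methoxymethyl ether of 19 F5. HCl in MeOH removes the methoxymethyl group to give 19.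

3. Step 13. The Lewis acid may attack the sulfate diester or promote protonation and cyclisation at the C5=C6 alkene in competition with ether cleavage, and demethylation next to the sulfated oxygen may stall. The fallback sets out from 20 and comes back at 23, with the order of events changed so that no sulfate meets BCl3 and no reductive step is needed. BCl3 and C6HMe5 act on 20 to give 2,3,6-trihydroxy-5-(decalinylmethyl)benzaldehyde F6, handled under argon. 1,1'-Carbonyldiimidazole (THF, 0 °C) bridges the catechol pair O4'/O5' as the cyclic carbonate F7 and leaves O2' free. SO3·pyridine sulfates O2' to the carbonate-protected aryl sulfate F8. LiOH in degassed aqueous THF at 0 °C opens the carbonate and gives 23 as its salt.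

**Further compounds**
F1 | step 10 | 4-(benzyloxy)-2-bromo-5-methoxyphenol | Oc1cc(OC)c(OCc2ccccc2)cc1Br
F2 | step 10 | 1-(benzyloxy)-5-bromo-2-methoxy-4-(methoxymethoxy)benzene | COCOc1cc(OC)c(OCc2ccccc2)cc1Br
F3 | step 10 | [5-(benzyloxy)-4-methoxy-2-(methoxymethoxy)phenyl][(1R,2R,8aR)-1,2,5,5-tetramethyl-1,2,3,5,6,7,8,8a-octahydronaphthalen-1-yl]methanol, both carbinol epimers | C[C@@H]1CC=C2[C@@H](CCCC2(C)C)[C@]1(C)C(O)c1cc(OCc2ccccc2)c(OC)cc1OCOC
F4 | step 10 | O-ester of F3 with S-methyl dithiocarbonic acid (xanthate) | C[C@@H]1CC=C2[C@@H](CCCC2(C)C)[C@]1(C)C(OC(=S)SC)c1cc(OCc2ccccc2)c(OC)cc1OCOC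
F5 | step 10 | 1-(benzyloxy)-2-methoxy-4-(methoxymethoxy)-5-{[(1R,2R,8aS)-1,2,5,5-tetramethyl-1,2,3,5,6,7,8,8a-octahydronaphthalen-1-yl]methyl}benzene | C[C@@H]1CC=C2[C@@H](CCCC2(C)C)[C@]1(C)Cc1cc(OCc2ccccc2)c(OC)cc1OCOC
F6 | step 13 | 2,3,6-trihydroxy-5-{[(1R,2R,8aS)-1,2,5,5-tetramethyl-1,2,3,5,6,7,8,8a-octahydronaphthalen-1-yl]methyl}benzaldehyde | C[C@@H]1CC=C2[C@@H](CCCC2(C)C)[C@]1(C)Cc1cc(O)c(O)c(C=O)c1O
F7 | step 13 | 5-hydroxy-2-oxo-6-{[(1R,2R,8aS)-1,2,5,5-tetramethyl-1,2,3,5,6,7,8,8a-octahydronaphthalen-1-yl]methyl}-1,3-benzodioxole-4-carbaldehyde | C[C@@H]1CC=C2[C@@H](CCCC2(C)C)[C@]1(C)Cc1cc2OC(=O)Oc2c(C=O)c1O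
F8 | step 13 | 4-formyl-2-oxo-6-{[(1R,2R,8aS)-1,2,5,5-tetramethyl-1,2,3,5,6,7,8,8a-octahydronaphthalen-1-yl]methyl}-1,3-benzodioxol-5-yl hydrogen sulfate | C[C@@H]1CC=C2[C@@H](CCCC2(C)C)[C@]1(C)Cc1cc2OC(=O)Oc2c(C=O)c1OS(=O)(=O)O
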